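**Retrosynthetic overview** (drimane numbering: C3 = ketone carbon, C4 = gem-dimethyl carbon, C5/C10 = ring fusion, C9 = carbon bearing the CH2OAr carbon C11)

1. The aryl ether is cut by Mitsunobu etherification of umbelliferone; C11 and the C9 centre come from a C9 ketone by methylenation and convex-face hydroboration.
2. Key disconnection is C3–C4 in the cyclohexanone ring: the ketone is a hydrolysed nitrile and the gem-dimethyl carbon a hydrogenated isopropenyl group, joined by a reductive alkene–nitrile radical cyclization (metal-hydride H-atom transfer, MHAT), a union of two carbons that are both electrophilic in polar terms.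
3. Enabling feature: ketone C3 sits directly beside quaternary C4, which hangs on ring-fusion carbon C5 of the methylcyclohexene ring; this C5–C(CH3)=CH2 unit with its ring is (S)-carvone.
4. The quaternary ring-fusion carbon C10 is built on carvone by two enolate alkylations (allyl, then methyl anti to isopropenyl); the allyl group becomes the CH2CH2CN arm.
5. Ring order: the coumarin rings (umbelliferone) and the methylcyclohexene ring (carvone) are bought; the cyclohexanone ring is the only skeletal ring made and is closed last, in step 5 (the dioxolane of steps 6–10 is only a protecting group).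

Key step: step 5

Remark: the target SMILES describes a cis-fused decalin with the angular methyl, the ring-fusion H and the H at C9 on one face and the carbon arms C1, C4 and C11 on the other; the route is built for this isomer.
Remark: LDA and 9-BBN are taken as commercial solutions.

**Step 1**
Reactants: 1 (S)-(+)-carvone
Product: 3 6-allylcarvone (both C6 epimers), via lithium dienolate 2 (not isolated)
Conditions: LDA, THF, −78 °C; allyl bromide, −78 → 0 °C
Reagents that add atoms: allyl bromide, C=CCBr
Why: Kinetic α′-deprotonation gives the cross-conjugated lithium dienolate, which is C-alkylated by the reactive allylic halide (enolate alkylation); the new centre forms as an epimer mixture that is erased in step 2.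

**Step 2**
Reactants: 3 6-allylcarvone
Product: 5 (5R,6S)-6-allyl-2,6-dimethyl-5-(prop-1-en-2-yl)cyclohex-2-en-1-one (allyl cis to isopropenyl), via lithium enolate 4 (not isolated)
Conditions: LDA, THF/DMPU, −78 °C; MeI, −78 → 0 °C
Reagents that add atoms: iodomethane, CI
Why: Stereoselective α′-alkylation of a carvone enolate: the tetrasubstituted enolate should be methylated anti to the neighbouring pseudoaxial isopropenyl group, so the quaternary carbon carries methyl trans and allyl cis to isopropenyl, as a cis ring fusion requires.

**Step 3**
Reactants: 5 allyl methyl carvone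
Product: 6 3-[(1S,6R)-1,3-dimethyl-2-oxo-6-(prop-1-en-2-yl)cyclohex-3-en-1-yl]propanal
Conditions: PdCl2(PhCN)2 (12 mol%), CuCl2·2H2O (12 mol%), AgNO2 (6 mol%), O2 (1 atm), t-BuOH/MeNO2 15:1, rt
Reagents that add atoms: dioxygen, O=O
Why: Aldehyde-selective (nitrite-modified, anti-Markovnikov) Wacker oxidation should act only on the monosubstituted allyl alkene, since the 1,1-disubstituted isopropenyl group and the enone alkene are poor substrates for oxypalladation.

**Step 4**
Reactants: 6 keto aldehyde
Product: 8 3-[(1S,6R)-1,3-dimethyl-2-oxo-6-(prop-1-en-2-yl)cyclohex-3-en-1-yl]propanenitrile, via aldimine 7 (not isolated)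
Conditions: I2 (1.1 equiv), 28% aq. NH3, THF, rt
Reagents that add atoms: ammonia, N
Why: Oxidative conversion of an aldehyde into a nitrile (condensation to the N–H aldimine, N-iodination, loss of HI) is mild enough to leave the alkenes and the hindered enone untouched.

**Step 5**
Reactants: 8 keto nitrile
Product: 10 (4aR,8aS)-2,5,5,8a-tetramethyl-4a,5,7,8-tetrahydronaphthalene-1,6(4H,8aH)-dione (cis-fused), via ketimine 9 (not isolated)
Conditions: Fe(acac)3 (30 mol%), PhSiH3 (2.5 equiv), degassed EtOH (0.02 M), 60 °C; then 1 M HCl, THF, rt
Reagents that add atoms: water, O
Why: Fe(acac)3/PhSiH3 forms an iron hydride that transfers a hydrogen atom to the CH2 terminus of the isopropenyl group (Markovnikov MHAT); the tertiary radical at the future gem-dimethyl carbon adds to the nitrile carbon, the iminyl radical is reduced to the N–H ketimine 9, and dilute acid hydrolyses it to the ketone. The closest known reaction type is the MHAT-initiated reductive cyclization of alkenyl nitriles to cyclic ketones, the hydride-catalysed form of the classical radical cyclization onto nitriles. The cyclohexanone ring closes in the 6-exo-dig mode (bond C3–C4) and can only be cis-fused, because the isopropenyl and cyanoethyl arms are cis on adjacent ring carbons. No new stereocentre arises: C4 becomes the achiral gem-dimethyl quaternary carbon (its second methyl is the former =CH2 plus the transferred H), and the ring-fusion configuration was fixed by carvone and step 2. The step needs H-atom transfer to the electron-rich 1,1-disubstituted alkene rather than to the electron-poor α-methyl enone alkene, and cyclization faster than radical reduction; the first should follow from the polarity and low hindrance of the isopropenyl group, the second from the cis-1,2 preorganisation on the ring, high dilution and the absence of any other acceptor within reach (the enone carbons could only be reached through four-membered rings).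

**Step 6**
Reactants: 10 cis-fused enedione
Product: 11 cis-fused enone with the saturated (C3) ketone protected as its 1,3-dioxolane
Conditions: (TMSOCH2)2, TMSOTf (5 mol%), CH2Cl2, −78 → −20 °C; pyridine quench
Reagents that add atoms: 1,2-bis(trimethylsilyloxy)ethane, C[Si](C)(C)OCCO[Si](C)(C)C
Why: Silyl-triflate-catalysed ketalization with the bis-silyl glycol ether should discriminate the saturated ketone from the conjugated enone carbonyl, which is far less electrophilic and flanked by a quaternary carbon.

**Step 7**
Reactants: 11 enone ketal
Product: 12 cis-fused diene ketal with exocyclic methylene at C9 conjugated to the ring alkene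
Conditions: Ph3PCH3Br, KOt-Bu, toluene, 90 °C
Reagents that add atoms: methyltriphenylphosphonium bromide, C[P+](c1ccccc1)(c1ccccc1)c1ccccc1.[Br-]
Why: Wittig methylenation with the non-stabilised ylide under forcing conditions should convert the hindered enone, which cannot enolise toward the quaternary carbon, while the ketal is stable to base.

**Step 8**
Reactants: 12 diene ketal
Product: 14 cis-fused homoallylic primary alcohol (CH2OH cis to the cyclohexane-ring carbons at C10 and C5 and trans to the angular methyl), via B-alkyl-9-BBN 13 (not isolated)
Conditions: 9-BBN, THF, 0 °C → rt; then NaOH, H2O2, 0 °C → rt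
Reagents that add atoms: hydrogen peroxide, OO
Why: Hydroboration–oxidation of the 1,3-diene places boron on the terminal CH2 of the exocyclic alkene (anti-Markovnikov; the trisubstituted ring alkene stays) and should deliver H to C9 syn from the convex face of the cis-decalin (the face of the angular methyl and ring-fusion H, the other being covered by the cyclohexane ring), which sets the C9 centre; oxidation proceeds with retention.

**Step 9**
Reactants: 14 primary alcohol; 15 umbelliferone (7-hydroxycoumarin)
Product: 16 umbelliferyl ether of 14 (dioxolane still in place)
Conditions: PPh3, DIAD, THF, 0 °C → rt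
Reagents that add atoms: none
Why: Mitsunobu etherification of a primary alcohol with an acidic phenol (pKa about 8) forms the alkyl aryl ether without touching any stereocentre, and the secondary ketal and the lactone are inert.

**Step 10**
Reactants: 16 ketal ether
Product: 17 7-{[(1R,4aS,8aS)-2,5,5,8a-tetramethyl-6-oxo-1,4,4a,5,6,7,8,8a-octahydronaphthalen-1-yl]methoxy}-2H-chromen-2-one (target)
Conditions: 1 M HCl, THF, rt
Reagents that add atoms: water, O
Why: Mild acid hydrolysis of the strained neopentyl dioxolane should release the ketone while the coumarin lactone, the aryl ether and the trisubstituted alkene survive.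

**Compound list**

1 | (S)-(+)-carvone | CC1=CC[C@H](C(C)=C)CC1=O | starting material
2 | lithium dienolate of carvone (not isolated) | [Li+].[O-]C1=C[C@@H](C(C)=C)CC=C1C | intermediate
3 | 6-allylcarvone, (5S), mixture of C6 epimers | CC1=CC[C@H](C(C)=C)C(CC=C)C1=O | intermediate
4 | lithium enolate of 6-allylcarvone (not isolated) | [Li+].[O-]C1=C(CC=C)[C@@H](C(C)=C)CC=C1C | intermediate
5 | (5R,6S)-6-allyl-2,6-dimethyl-5-(prop-1-en-2-yl)cyclohex-2-en-1-one | CC1=CC[C@H](C(C)=C)[C@](C)(CC=C)C1=O | intermediate
6 | 3-[(1S,6R)-1,3-dimethyl-2-oxo-6-(prop-1-en-2-yl)cyclohex-3-en-1-yl]propanal | CC1=CC[C@H](C(C)=C)[C@](C)(CCC=O)C1=O | intermediate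
7 | N–H aldimine of 6 (not isolated) | CC1=CC[C@H](C(C)=C)[C@](C)(CCC=N)C1=O | intermediate
8 | 3-[(1S,6R)-1,3-dimethyl-2-oxo-6-(prop-1-en-2-yl)cyclohex-3-en-1-yl]propanenitrile | CC1=CC[C@H](C(C)=C)[C@](C)(CCC#N)C1=O | intermediate
9 | cis-fused bicyclic N–H ketimine (not isolated) | CC1=CC[C@@H]2C(C)(C)C(=N)CC[C@]2(C)C1=O | intermediate
10 | (4aR,8aS)-2,5,5,8a-tetramethyl-4a,5,7,8-tetrahydronaphthalene-1,6(4H,8aH)-dione, cis-fused | CC1=CC[C@@H]2C(C)(C)C(=O)CC[C@]2(C)C1=O | intermediate
11 | cis-fused enone, C3 ketone as 1,3-dioxolane | CC1=CC[C@@H]2C(C)(C)C3(OCCO3)CC[C@]2(C)C1=O | intermediate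
12 | cis-fused 9-methylene diene ketal | CC1=CC[C@@H]2C(C)(C)C3(OCCO3)CC[C@]2(C)C1=C | intermediate
13 | B-alkyl-9-BBN adduct of 12 (not isolated) | CC1=CC[C@@H]2C(C)(C)C3(OCCO3)CC[C@]2(C)[C@@H]1CB1C2CCCC1CCC2 | intermediate
14 | cis-fused homoallylic primary alcohol, ketal | CC1=CC[C@@H]2C(C)(C)C3(OCCO3)CC[C@]2(C)[C@@H]1CO | intermediate
15 | umbelliferone (7-hydroxycoumarin) | Oc1ccc2ccc(=O)oc2c1 | starting material
16 | umbelliferyl ether, ketal | CC1=CC[C@@H]2C(C)(C)C3(OCCO3)CC[C@]2(C)[C@@H]1COc1ccc2ccc(=O)oc2c1 | intermediate
17 | 7-{[(1R,4aS,8aS)-2,5,5,8a-tetramethyl-6-oxo-1,4,4a,5,6,7,8,8a-octahydronaphthalen-1-yl]methoxy}-2H-chromen-2-one | CC1=CC[C@@H]2C(C)(C)C(=O)CC[C@]2(C)[C@@H]1COc1ccc2ccc(=O)oc2c1 | target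

**Step count:** 10 steps in total; longest linear sequence 10 steps (from (S)-carvone; umbelliferone enters in step 9).

**Steps most likely to fail**

Step 5 (key step). The tertiary radical may be quenched by hydride before the slow 6-exo addition to the nitrile (net hydrogenation of the isopropenyl group), or the enone may be conjugate-reduced by the metal hydride. The fallback sets out from nitrile 8: Markovnikov addition of HBr (33% HBr in AcOH, 0 °C) should give the tertiary bromide F1. Slow addition of Bu3SnH with AIBN in benzene at 80 °C then generates the same tertiary radical by bromine abstraction in a chain process with a low stationary hydride concentration, so that the classical tin-hydride cyclization onto the nitrile has time to occur. Acidic work-up of ketimine 9 returns to the route at dione 10.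

Step 8. Facial discrimination in the hydroboration may be poor, or the diene may be hydroborated twice. The fallback sets out from enone ketal 11: Wittig reaction with Ph3P=CHOMe (from MeOCH2PPh3Cl and KHMDS) should give the methoxymethylene diene F2. Brief hydrolysis with dilute aqueous acid at 0 °C (the enol ether cleaves much faster than the dioxolane), with kinetic α-protonation on the convex face, should give the β,γ-unsaturated aldehyde F3. Its configuration next to the formyl group can still be corrected by base equilibration or by kinetic reprotonation of its dienolate. NaBH4 in MeOH returns to the route at alcohol 14.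

Step 3. Regiocontrol of the oxypalladation may be lost (methyl ketone formation), or the allyl alkene may isomerise into conjugation-free internal positions. The fallback sets out from 5: hydroboration with disiamylborane (THF, 0 °C), which is selective for the monosubstituted alkene over the isopropenyl group and slow with the hindered enone, should give the alkyl(disiamyl)borane F4 (not isolated). NaOH/H2O2 gives the primary alcohol F5, and Dess–Martin periodinane oxidation returns to the route at aldehyde 6.

**Further compounds**

F1 | step 5 | tertiary bromide (HBr adduct of 8) | CC1=CC[C@H](C(C)(C)Br)[C@](C)(CCC#N)C1=O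
F2 | step 8 | methoxymethylene diene ketal (enol ether, E/Z) | CC1=CC[C@@H]2C(C)(C)C3(OCCO3)CC[C@]2(C)C1=COC
F3 | step 8 | β,γ-unsaturated aldehyde ketal | CC1=CC[C@@H]2C(C)(C)C3(OCCO3)CC[C@]2(C)[C@@H]1C=O
F4 | step 3 | alkyl(disiamyl)borane from 5 | CC1=CC[C@H](C(C)=C)[C@](C)(CCCB(C(C)C(C)C)C(C)C(C)C)C1=O
F5 | step 3 | primary alcohol from 5 | CC1=CC[C@H](C(C)=C)[C@](C)(CCCO)C1=O
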